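(The numbers in the tables are calculated with constants of no real substance.)

A charge of nucleophile cannot serve as many electrophiles as it has molecules if the acid from each turnover takes a second nucleophile away. That was my starting point.

| flask | electrophile | nucleophile | free base | remark | time |
|---|---|---|---|---|---|
| teal | 1 M | 1 equiv | 0.74 equiv | run made earlier |  |
| grey | 1 M | 1 equiv | 1.7 equiv | run made earlier |  |
| flask | 1.0 M | 1.00 equiv | 1.10 equiv |  | 2.5 h |

- teal (time / min: electrophile / %, target / %): 30.0: 40.7, 47.3; 60.0: 26.0, 44.1; 90.0: 21.6, 42.3; 120: 15.2, 38.8
- grey (time / min: electrophile / %, target / %): 15.0: 43.6, 47.7; 40.0: 30.4, 49.3; 80.0: 17.5, 45.6; 120: 11.6, 41.8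

(readings scatter by 1 percentage point)

- the earlier runs were read with a standard deviation of 1 percentage point
- steps thought possible: acid set free + free base <-> salt of the base; electrophile + nucleophile -> acid set free + target; nucleophile + acid set free <-> protonated nucleophile; target -> over-reaction product; electrophile <-> dormant form
- what has gone from electrophile into another species counts as reacted, even if it can come back
- the earlier runs do not show how much of nucleophile is bound; that part of a forecast is a guess

* part of the electrophile that has reacted at 2.5 h
* share of the unused nucleophile that is free and not bound as protonated nucleophile, at 2.5 h

Here c is the part of the electrophile reacted and fr the free share of the unused nucleophile.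

In the first instants, electrophile and nucleophile make target and acid, and free base and nucleophile can both catch that acid. The earliest targets read 47.3 % at 30.0 min in teal and 47.7 % at 15.0 min in grey, although grey held 2.30 times the base. So I took the nucleophile as the quick catcher. This gave my burst ceiling, 50.0 % of the electrophile in the flask: the target made if each turnover uses one nucleophile and binds another, which is half the nucleophile charge.

In the middle, I pictured the free base drawing acid off slowly, each acid drawn releasing nucleophile for further turnover. I read the fall of electrophile in teal from 30.0 min to 120 min as pseudo-first-order, with a time constant of 91.4 min.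

For the end, I interpolated the electrophile at 120 min by base charge, which gave 13.8 %. Running that on to 2.5 h gave c of 90.0 %. For fr I had a guess, and it was low, since I took the nucleophile as the quick catcher.

The forecast said 89.5 % for c, a little below mine, and 73 % for fr, above my low guess. Its ground was: “The acid must therefore share between base and nucleophile, with the base favoured only about fivefold.”

The flask gave 90.9 % for c and 8.47 % for fr, far below the forecast's fr.

    acid set free + free base ⇌ salt of the base (K = 1030 M⁻¹, k = 36.5 M⁻¹ h⁻¹)
    electrophile + nucleophile → acid set free + target (k = 19.5 M⁻¹ h⁻¹)
    nucleophile + acid set free ⇌ protonated nucleophile, settled at all times (K = 2400 M⁻¹)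
    target → over-reaction product (k = 0.325 h⁻¹)
    electrophile ⇌ dormant form (K = 27.4, k = 0.296 h⁻¹)

At 0.250 h the flask held 0.465 M protonated nucleophile against 0.0398 M salt of the base, with target and over-reaction product together at 51.3 %, a little above the ceiling of 50.0 %. The same flask with 1.70 equiv of nucleophile has a ceiling of 85.0 %, which puts 15.0 % of its electrophile beyond the ceiling. At 2.50 h that neighbour held 0.286 % electrophile, less than the 9.13 % in the flask.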